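**Retrosynthetic overview**
1. Feature: ring B of the target (C5, C6, C7, C8, C9, C20, C10) is an abietane ring B in which aryl carbon C9 has moved from C10 to C20, so all twenty carbons, C4, C5 and the oxygenated isopropyl ring C map onto carnosic acid 1.
2. Target 32 ⇐ MOM removal and autoxidation to the hydroxyquinone, Luche reduction at C1, DDQ dehydrogenation C6–C7, SeO2 oxidation at C1 ⇐ icetexane lactone 25.
3. 25 ⇐ 1,2-aryl shift of the neopentyl mesylate 24 (C9–C20 formed, C9–C10 broken; ring B goes from six to seven atoms).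
4. 24 ⇐ γ-lactone C19(=O)–O–C6 made before the shift: 6β-OH from the 6,7-alkene, then 6β-oxygen-directed δ-C–H silylation of the C19 methyl and oxidation. C19 is reached from O6 and not from a C20 alkoxyl radical, which would lose formaldehyde or abstract at C2/C6.
5. Ring order: rings A, B (six-membered) and C from 1; C14–O by Teuber oxidation; lactone ring (step 11); ring B enlargement (step 14); quinone last (step 18).

Key step: step 14

Assumption (chemistry): in carnosic acid the carboxyl group and the unhindered O12 are alkylated before the peri, hydrogen-bonded O11; otherwise the monoethers are separated at compound 3.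

**Step 1**
Reactants: 1 carnosic acid; 2 chloromethyl methyl ether
Product: 3 methoxymethyl 11-hydroxy-12-(methoxymethoxy)abieta-8,11,13-trien-20-oate
Conditions: MOMCl (2.2 equiv), iPr2NEt, CH2Cl2, 0 °C, Ar
Reagents that add atoms: chloromethyl methyl ether, COCCl
Why: Williamson-type O-alkylation in which the carboxylate and the open 12-phenol should react first, leaving the 11-OH (peri to C1/C20, hydrogen-bonded to the carboxyl oxygen) free for step 2.

**Step 2**
Reactants: 3; 4 Fremy's salt, (KSO3)2NO
Product: 5 methoxymethyl 12-(methoxymethoxy)-11,14-dioxoabieta-8,12-dien-20-oate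
Conditions: (KSO3)2NO, KH2PO4 buffer, acetone/H2O, rt
Reagents that add atoms: Fremy's salt, [K+].[K+].[O]N(S(=O)(=O)[O-])S(=O)(=O)[O-]
Why: Teuber oxidation of the free 11-phenol, whose para position C14 carries hydrogen, should give the 11,14-para-quinone and so install the C14 oxygen of the target.

**Step 3**
Reactants: 5; 2 chloromethyl methyl ether
Product: 7 methoxymethyl 11,12,14-tris(methoxymethoxy)abieta-8,11,13-trien-20-oate, via hydroquinone 6 (not isolated)
Conditions: Na2S2O4, EtOAc/H2O, rt; then NaH, MOMCl, DMF, 0 °C to rt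
Reagents that add atoms: chloromethyl methyl ether, COCCl
Why: dithionite reduction of the quinone followed by Williamson alkylation of the hydroquinone should give an air-stable, electron-rich arene with no aryl C–H, protected by groups that can be removed at the end without protic acid.

**Step 4**
Reactants: 7
Product: 8 11,12,14-tris(methoxymethoxy)abieta-8,11,13-trien-20-ol
Conditions: LiAlH4, THF, 0 °C to reflux
Reagents that add atoms: none
Why: hydride reduction of the hindered ester to the neopentyl alcohol, done before any 6β-oxygen exists because a C20 ester would be acylated by a syn-axial 6β-hydroxyl to a γ-lactone.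

**Step 5**
Reactants: 8; 9 benzyl bromide
Product: 10 20-benzyloxy-11,12,14-tris(methoxymethoxy)abieta-8,11,13-triene
Conditions: NaH, BnBr, Bu4NI (cat.), DMF, 0 °C to rt
Reagents that add atoms: benzyl bromide, BrCc1ccccc1
Why: Williamson etherification; the benzyl ether carries the C20 oxygen through the oxidations at C6 and C19 and is later removed by neutral hydrogenolysis while the molecule has no alkene.

**Step 6**
Reactants: 10
Product: 11 20-benzyloxy-11,12,14-tris(methoxymethoxy)abieta-6,8,11,13-tetraene
Conditions: DDQ (1.1 equiv), benzene, 4 Å MS, 60 °C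
Reagents that add atoms: none
Why: DDQ dehydrogenation by hydride abstraction from benzylic C7 (cation stabilised by the para C12 and ortho C14 oxygens) and loss of H6 should give the 6,7-alkene, and the quaternary C10 excludes further aromatisation.

**Step 7**
Reactants: 11; 12 hydrogen peroxide
Product: 14 20-benzyloxy-11,12,14-tris(methoxymethoxy)abieta-8,11,13-trien-6α-ol, via C6 alkylborane 13 (not isolated)
Conditions: BH3·THF, THF, 0 °C to rt; then NaOH, H2O2, 0 °C
Reagents that add atoms: hydrogen peroxide, OO
Why: hydroboration–oxidation should place boron on the non-benzylic C6 of the electron-rich styrene from the open alpha face (the beta face carries the axial C19 methyl and C20 CH2OBn), a cation-free hydration whose C6 configuration is corrected in steps 8 and 9.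

**Step 8**
Reactants: 14
Product: 15 20-benzyloxy-11,12,14-tris(methoxymethoxy)abieta-8,11,13-trien-6-one
Conditions: Dess–Martin periodinane, NaHCO3, CH2Cl2, 0 °C to rt
Reagents that add atoms: none
Why: Dess–Martin oxidation of the secondary alcohol under buffered conditions, which should leave the C5 alpha-hydrogen next to the new ketone unepimerised.

**Step 9**
Reactants: 15
Product: 16 20-benzyloxy-11,12,14-tris(methoxymethoxy)abieta-8,11,13-trien-6β-ol
Conditions: NaBH4, MeOH/THF, 0 °C
Reagents that add atoms: none
Why: borohydride reduction in which hydride should attack the 6-ketone from the alpha face, anti to the two beta-axial substituents on C4 and C10, setting the axial 6β-OH syn to the C19 methyl.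

**Step 10**
Reactants: 16; 12 hydrogen peroxide
Product: 19 20-benzyloxy-11,12,14-tris(methoxymethoxy)abieta-8,11,13-triene-6β,19-diol, via silyl ether 17 (not isolated), via oxasilinane 18 (not isolated)
Conditions: Et2SiH2, [Ir(cod)OMe]2 (cat.), THF, rt; then [Rh(cod)Cl]2/Xantphos (cat.), norbornene, THF, 100 °C; then H2O2, KHCO3, KF, THF/MeOH, 50 °C
Reagents that add atoms: hydrogen peroxide, OO
Why: hydroxyl-directed C–H silylation followed by Tamao–Fleming oxidation, in which the 6β-O–SiHEt2 group should deliver silicon to the only primary δ C–H it can reach, the syn-axial C19 methyl (C4 and C10 are quaternary, C8 is aromatic, the C20 CH2 is a secondary C–H, the arene has no C–H), so that the tether geometry makes C4 a stereocentre with the beta carbon oxidised; an oxygen-centred radical is avoided because it would attack the activated C20 hydrogens or fragment toward benzylic C7.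

**Step 11**
Reactants: 19
Product: 21 20-benzyloxy-11,12,14-tris(methoxymethoxy)abieta-8,11,13-trien-19,6β-olide, via lactol 20 (not isolated)
Conditions: TEMPO (cat.), PhI(OAc)2, CH2Cl2, rt
Reagents that add atoms: none
Why: oxoammonium (TEMPO/PhI(OAc)2) oxidative lactonisation of a 1,4-diol, in which the primary C19 alcohol is oxidised to the aldehyde, closes with the 6β-OH to the lactol and is oxidised again to the cis-fused γ-lactone, the hindered secondary alcohol itself not being oxidised.

**Step 12**
Reactants: 21
Product: 22 20-hydroxy-11,12,14-tris(methoxymethoxy)abieta-8,11,13-trien-19,6β-olide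
Conditions: H2 (1 atm), Pd/C, EtOAc, rt
Reagents that add atoms: none
Why: hydrogenolysis of the benzyl ether under neutral conditions, so that the freed C20 alcohol should not transacylate the neighbouring lactone.

**Step 13**
Reactants: 22; 23 methanesulfonyl chloride
Product: 24 20-mesyloxy-11,12,14-tris(methoxymethoxy)abieta-8,11,13-trien-19,6β-olide
Conditions: MsCl, Et3N, CH2Cl2, −20 °C; used crude
Reagents that add atoms: methanesulfonyl chloride, CS(=O)(=O)Cl
Why: sulfonylation through sulfene, which works on hindered neopentyl alcohols, kept cold because the product is set up for aryl-assisted ionisation.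

**Step 14**
Reactants: 24
Product: 25 11,12,14-tris(methoxymethoxy)-9(10→20)-abeo-abieta-8,11,13,10(20)-tetraen-19,6β-olide
Conditions: 2,6-lutidine, (CF3)2CHOH, 40 °C
Reagents that add atoms: none
Why: Ionisation of the neopentyl C20–O bond in the ionising, weakly nucleophilic solvent is assisted by the electron-rich ring: C9 bridges C10 and C20 in a phenonium ion stabilised by the ortho C11 oxygen, the C9–C10 bond breaks, and the tertiary C10 cation loses a C20 proton to lutidine to give the arene-conjugated C10=C20 alkene. The closest known reaction type is the Wagner–Meerwein 1,2-aryl shift of neophyl-type sulfonates, as in the abietane-to-icetexane rearrangement of 20-sulfonyloxy-abietatrienes. The seven-membered ring B is not closed end to end but arises by ring enlargement: C9–C20 forms by 3-exo attack of the aryl π system on C20 and the six-membered ring opens at C9–C10. No stereocentre is created; C10 becomes trigonal and C4, C5 and C6 are not involved. The step needs aryl rather than alkyl (C1, C5) migration, which the anchimeric assistance of the trioxygenated ring secures, and proton loss toward C20 rather than C1 or C5, which conjugation with the arene favours. The 19-carboxyl is tied to the 6β-oxygen as the lactone, so its carbonyl oxygen can reach neither C20 nor the C10 cation.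

**Step 15**
Reactants: 25; 26 selenium dioxide
Product: 28 1-oxo-11,12,14-tris(methoxymethoxy)-9(10→20)-abeo-abieta-8,11,13,10(20)-tetraen-19,6β-olide, via allylic alcohol 27 (not isolated)
Conditions: SeO2, pyridine (cat.), 1,4-dioxane, 80 °C
Reagents that add atoms: selenium dioxide, O=[Se]=O
Why: Riley allylic oxidation (ene reaction at C10=C20 with selenium on C20, then [2,3]-sigmatropic shift) should oxygenate the allylic CH2 at C1 in preference to the tertiary C5–H and carry the alcohol on to the enone, and is run before C6=C7 exists so that C5–H is not doubly allylic.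

**Step 16**
Reactants: 28
Product: 29 1-oxo-11,12,14-tris(methoxymethoxy)-9(10→20)-abeo-abieta-6,8,11,13,10(20)-pentaen-19,6-olide
Conditions: DDQ (1.1 equiv), 1,4-dioxane, 60 °C
Reagents that add atoms: none
Why: DDQ dehydrogenation by hydride abstraction from benzylic C7 and loss of the only adjacent hydrogen (H6) should give the arene-conjugated enol lactone, while the C1 carbonyl on C10 disfavours hydride loss from C5 toward a benzotropylium ion.

**Step 17**
Reactants: 29
Product: 30 1β-hydroxy-11,12,14-tris(methoxymethoxy)-9(10→20)-abeo-abieta-6,8,11,13,10(20)-pentaen-19,6-olide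
Conditions: NaBH4, CeCl3·7H2O, MeOH, −40 °C
Reagents that add atoms: none
Why: Luche 1,2-reduction of the enone, in which axial hydride attack from the alpha face (syn to H5, unhindered) should give the equatorial 1β-alcohol, the hindered enol-lactone carbonyl on quaternary C4 staying intact at low temperature.

**Step 18**
Reactants: 30
Product: 32 target, via hydroxyhydroquinone 31 (not isolated)
Conditions: TMSOTf, 2,2'-bipyridyl, CH2Cl2, 0 °C; then H2O; then air, EtOAc, rt
Reagents that add atoms: none
Why: buffered Lewis-acid cleavage of the aryl MOM ethers without free protic acid (so the ionisable allylic C1–OH and the enol lactone should survive), followed by spontaneous autoxidation of the 11,12,14-trihydroxyarene to the 12-hydroxy-11,14-quinone.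

**Compound list**
1 | carnosic acid | CC(C)c1cc2CC[C@H]3C(C)(C)CCC[C@]3(C(=O)O)c2c(O)c1O | starting material
2 | chloromethyl methyl ether | COCCl | starting material
3 | methoxymethyl 11-hydroxy-12-(methoxymethoxy)abieta-8,11,13-trien-20-oate | CC(C)c1cc2CC[C@H]3C(C)(C)CCC[C@]3(C(=O)OCOC)c2c(O)c1OCOC | intermediate
4 | Fremy's salt, dipotassium nitrosodisulfonate (KSO3)2NO | [K+].[K+].[O]N(S(=O)(=O)[O-])S(=O)(=O)[O-] | starting material
5 | methoxymethyl 12-(methoxymethoxy)-11,14-dioxoabieta-8,12-dien-20-oate | CC(C)C1=C(OCOC)C(=O)C2=C(CC[C@H]3C(C)(C)CCC[C@@]32C(=O)OCOC)C1=O | intermediate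
6 | methoxymethyl 11,14-dihydroxy-12-(methoxymethoxy)abieta-8,11,13-trien-20-oate (hydroquinone) | CC(C)c1c(O)c2CC[C@H]3C(C)(C)CCC[C@]3(C(=O)OCOC)c2c(O)c1OCOC | intermediate (not isolated)
7 | methoxymethyl 11,12,14-tris(methoxymethoxy)abieta-8,11,13-trien-20-oate | CC(C)c1c(OCOC)c2CC[C@H]3C(C)(C)CCC[C@]3(C(=O)OCOC)c2c(OCOC)c1OCOC | intermediate
8 | 11,12,14-tris(methoxymethoxy)abieta-8,11,13-trien-20-ol | CC(C)c1c(OCOC)c2CC[C@H]3C(C)(C)CCC[C@]3(CO)c2c(OCOC)c1OCOC | intermediate
9 | benzyl bromide | BrCc1ccccc1 | starting material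
10 | 20-benzyloxy-11,12,14-tris(methoxymethoxy)abieta-8,11,13-triene | CC(C)c1c(OCOC)c2CC[C@H]3C(C)(C)CCC[C@]3(COCc4ccccc4)c2c(OCOC)c1OCOC | intermediate
11 | 20-benzyloxy-11,12,14-tris(methoxymethoxy)abieta-6,8,11,13-tetraene | CC(C)c1c(OCOC)c2C=C[C@H]3C(C)(C)CCC[C@]3(COCc4ccccc4)c2c(OCOC)c1OCOC | intermediate
12 | hydrogen peroxide | OO | starting material
13 | C6 alkylborane (6α-boryl adduct of 11) | CC(C)c1c(OCOC)c2C[C@H](B)[C@H]3C(C)(C)CCC[C@]3(COCc4ccccc4)c2c(OCOC)c1OCOC | intermediate (not isolated)
14 | 20-benzyloxy-11,12,14-tris(methoxymethoxy)abieta-8,11,13-trien-6α-ol | CC(C)c1c(OCOC)c2C[C@H](O)[C@H]3C(C)(C)CCC[C@]3(COCc4ccccc4)c2c(OCOC)c1OCOC | intermediate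
15 | 20-benzyloxy-11,12,14-tris(methoxymethoxy)abieta-8,11,13-trien-6-one | CC(C)c1c(OCOC)c2CC(=O)[C@H]3C(C)(C)CCC[C@]3(COCc4ccccc4)c2c(OCOC)c1OCOC | intermediate
16 | 20-benzyloxy-11,12,14-tris(methoxymethoxy)abieta-8,11,13-trien-6β-ol | CC(C)c1c(OCOC)c2C[C@@H](O)[C@H]3C(C)(C)CCC[C@]3(COCc4ccccc4)c2c(OCOC)c1OCOC | intermediate
17 | 6β-O-diethyl(hydrido)silyl ether of 16 | CC(C)c1c(OCOC)c2C[C@@H](O[SiH](CC)CC)[C@H]3C(C)(C)CCC[C@]3(COCc4ccccc4)c2c(OCOC)c1OCOC | intermediate (not isolated)
18 | 6β-O,19-C-diethylsilylene oxasilinane | CC(C)c1c(OCOC)c2C[C@H]3O[Si](CC)(CC)C[C@@]4(C)CCC[C@](COCc5ccccc5)(c2c(OCOC)c1OCOC)[C@@H]34 | intermediate (not isolated)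
19 | 20-benzyloxy-11,12,14-tris(methoxymethoxy)abieta-8,11,13-triene-6β,19-diol | CC(C)c1c(OCOC)c2C[C@@H](O)[C@H]3[C@@](C)(CO)CCC[C@]3(COCc4ccccc4)c2c(OCOC)c1OCOC | intermediate
20 | 20-benzyloxy-6β,19-epoxy-11,12,14-tris(methoxymethoxy)abieta-8,11,13-trien-19-ol (lactol, C19 epimers) | CC(C)c1c(OCOC)c2C[C@H]3OC(O)[C@@]4(C)CCC[C@](COCc5ccccc5)(c2c(OCOC)c1OCOC)[C@@H]34 | intermediate (not isolated)
21 | 20-benzyloxy-11,12,14-tris(methoxymethoxy)abieta-8,11,13-trien-19,6β-olide | CC(C)c1c(OCOC)c2C[C@H]3OC(=O)[C@@]4(C)CCC[C@](COCc5ccccc5)(c2c(OCOC)c1OCOC)[C@@H]34 | intermediate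
22 | 20-hydroxy-11,12,14-tris(methoxymethoxy)abieta-8,11,13-trien-19,6β-olide | CC(C)c1c(OCOC)c2C[C@H]3OC(=O)[C@@]4(C)CCC[C@](CO)(c2c(OCOC)c1OCOC)[C@@H]34 | intermediate
23 | methanesulfonyl chloride | CS(=O)(=O)Cl | starting material
24 | 20-mesyloxy-11,12,14-tris(methoxymethoxy)abieta-8,11,13-trien-19,6β-olide | CC(C)c1c(OCOC)c2C[C@H]3OC(=O)[C@@]4(C)CCC[C@](COS(C)(=O)=O)(c2c(OCOC)c1OCOC)[C@@H]34 | intermediate (key-step precursor)
25 | 11,12,14-tris(methoxymethoxy)-9(10→20)-abeo-abieta-8,11,13,10(20)-tetraen-19,6β-olide | CC(C)c1c(OCOC)c(OCOC)c2C=C3CCC[C@]4(C)C(=O)O[C@H](Cc2c1OCOC)[C@H]34 | intermediate (key-step product)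
26 | selenium dioxide | O=[Se]=O | starting material
27 | 1-hydroxy derivative of 25 (allylic alcohol, C1 epimers) | CC(C)c1c(OCOC)c(OCOC)c2C=C3C(O)CC[C@]4(C)C(=O)O[C@H](Cc2c1OCOC)[C@H]34 | intermediate (not isolated)
28 | 1-oxo-11,12,14-tris(methoxymethoxy)-9(10→20)-abeo-abieta-8,11,13,10(20)-tetraen-19,6β-olide | CC(C)c1c(OCOC)c(OCOC)c2C=C3C(=O)CC[C@]4(C)C(=O)O[C@H](Cc2c1OCOC)[C@H]34 | intermediate
29 | 1-oxo-11,12,14-tris(methoxymethoxy)-9(10→20)-abeo-abieta-6,8,11,13,10(20)-pentaen-19,6-olide | CC(C)c1c(OCOC)c(OCOC)c2C=C3C(=O)CC[C@]4(C)C(=O)OC(=Cc2c1OCOC)[C@H]34 | intermediate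
30 | 1β-hydroxy-11,12,14-tris(methoxymethoxy)-9(10→20)-abeo-abieta-6,8,11,13,10(20)-pentaen-19,6-olide | CC(C)c1c(OCOC)c(OCOC)c2C=C3[C@H](O)CC[C@]4(C)C(=O)OC(=Cc2c1OCOC)[C@H]34 | intermediate
31 | 1β,11,12,14-tetrahydroxy-9(10→20)-abeo-abieta-6,8,11,13,10(20)-pentaen-19,6-olide (hydroxyhydroquinone) | CC(C)c1c(O)c(O)c2C=C3[C@H](O)CC[C@]4(C)C(=O)OC(=Cc2c1O)[C@H]34 | intermediate (not isolated)
32 | target | CC(C)C1=C(O)C(=O)C2=C(C=C3OC(=O)[C@@]4(C)CC[C@@H](O)C(=C2)[C@@H]34)C1=O | target

**Step count**
Total: 18 steps. Longest linear sequence: 18 steps, from carnosic acid 1.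

**Steps most likely to fail**

Step 10. The rhodium silyl species may fail to insert into the congested neopentyl C19–H, or may attack the C20 methylene, so that oxidation returns 16 or oxygenates the wrong carbon. The fallback sets out from 16 and replaces metal-catalysed silylation by a radical 1,5-hydrogen transfer. Hydrogenolysis (H2, Pd/C) should give the 6β,20-diol F1. Selective sulfonylation of the primary hydroxyl (MsCl 1.05 equiv, Et3N, −40 °C) should give the 20-monomesylate F2, in which the sulfonate makes the C20 hydrogens poor donors toward an electrophilic alkoxyl radical. The hypoiodite reaction (Pb(OAc)4, I2, CaCO3, cyclohexane, hν, 40 °C, aqueous work-up) should then functionalise the C19 methyl twice from the 6β-alkoxyl radical and give the 19-lactol F3. Oxidation with TEMPO/PhI(OAc)2 leads to the mesylate 24, where the fallback rejoins the route.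

Step 15. The ene step may remove the tertiary C5–H instead of a C1–H, or SeO2 may attack benzylic C7, so the oxygen lands on the wrong carbon. The fallback sets out from 25 and moves the oxygen in by epoxide chemistry. Epoxidation (mCPBA, NaHCO3, CH2Cl2) should give the 10,20-epoxide F4. Eliminative opening with Et2Al(TMP) (diethylaluminium 2,2,6,6-tetramethylpiperidide) removes a C1 proton and should give the 20-hydroxy-1(10)-ene F5. A 1,3-allylic transposition catalysed by Ph3SiOReO3 should move the hydroxyl to C1 and the alkene back into conjugation with the arene, giving 27. Dess–Martin oxidation of 27 gives the enone 28, where the fallback rejoins the route.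

Step 14. The C10 cation may lose a proton toward C1 or C5, giving non-conjugated alkene isomers instead of the C10=C20 styrene. The fallback sets out from 24 and does not rely on kinetic proton loss. The solvolysis is run as before and the crude alkene mixture, whose main contaminant should be the 1(10)-ene F6, is not separated. It is isomerised in a separate operation by metal-hydride hydrogen-atom transfer (Co(salen)Cl, PhSiH3 catalytic, benzene, rt), which equilibrates through the tertiary C10 radical toward the arene-conjugated 25, where the fallback rejoins the route.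

**Further compounds**
F1 | step 10 | 11,12,14-tris(methoxymethoxy)abieta-8,11,13-triene-6β,20-diol | CC(C)c1c(OCOC)c2C[C@@H](O)[C@H]3C(C)(C)CCC[C@]3(CO)c2c(OCOC)c1OCOC
F2 | step 10 | 20-mesyloxy-11,12,14-tris(methoxymethoxy)abieta-8,11,13-trien-6β-ol | CC(C)c1c(OCOC)c2C[C@@H](O)[C@H]3C(C)(C)CCC[C@]3(COS(C)(=O)=O)c2c(OCOC)c1OCOC
F3 | step 10 | 6β,19-epoxy-20-mesyloxy-11,12,14-tris(methoxymethoxy)abieta-8,11,13-trien-19-ol (lactol) | CC(C)c1c(OCOC)c2C[C@H]3OC(O)[C@@]4(C)CCC[C@](COS(C)(=O)=O)(c2c(OCOC)c1OCOC)[C@@H]34
F4 | step 15 | 10,20-epoxide of 25 | CC(C)c1c(OCOC)c(OCOC)c2C5OC53CCC[C@]4(C)C(=O)O[C@H](Cc2c1OCOC)[C@H]34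
F5 | step 15 | 20-hydroxy-11,12,14-tris(methoxymethoxy)-9(10→20)-abeo-abieta-1(10),8,11,13-tetraen-19,6β-olide | CC(C)c1c(OCOC)c(OCOC)c2C(O)C3=CCC[C@]4(C)C(=O)O[C@H](Cc2c1OCOC)[C@H]34
F6 | step 14 | 11,12,14-tris(methoxymethoxy)-9(10→20)-abeo-abieta-1(10),8,11,13-tetraen-19,6β-olide | CC(C)c1c(OCOC)c(OCOC)c2CC3=CCC[C@]4(C)C(=O)O[C@H](Cc2c1OCOC)[C@H]34
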